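**Proposed synthesis of (3S)-7,2'-dihydroxy-4'-methoxy-5'-prenylisoflavanone (18) by carbene-catalysed Stetter closure onto a ring B ortho-quinone methide**

## The problem

The target is a 3-arylchroman-4-one: ring A (a resorcinol) is fused to pyranone ring C, and ring B hangs on C3. C3 is the only stereocentre. It is α to the C4 ketone and benzylic, so it epimerises easily under base or acid and no other stereocentre can relay or correct it. It must therefore be set by a reagent, late, and then left alone. The 5'-prenyl group rules out hydrogenation, strong acid and free electrophilic halogen once it is in place. A 2'-hydroxyisoflavanone also loses water under acid to give the pterocarpene, so the endgame has to be close to neutral. The enabling feature is that C3 is bonded to C1' of ring B, which carries a hydroxyl at C2'. C3 and C1' can therefore be unmasked as an ortho-quinone methide whose electrophilic carbon is C3. C4 is an aryl ketone carbon on ring A and can arrive as the acyl anion of a ring A salicylaldehyde. The O1–C2 ether then serves as a two-atom tether that makes the C3–C4 bond formation a six-membered ring closure.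

## Retrosynthesis

**Target 18 from 17.** Only the O7–Si bond is cut. A triisopropylsilyl ether is chosen at O7 because it leaves with buffered fluoride at 0 °C, where neither C3 nor the prenyl group is at risk. An acetal at O7 would need acid at the very end. A free 7-hydroxyl para to the aldehyde would be deprotonated in the key step and switch the aldehyde off.

**Isoflavanone 17 from sulfone aldehyde 15.** The C3–C4 bond is cut, which opens ring C. Among the ring C bonds this is the only cut that creates the stereocentre in an irreversible C–C bond formation under catalyst control. Cutting O1–C2 would make C3 by protonation, and cutting C4–C4a would deliver C4 at the wrong oxidation level. Precursor 15 has no ring C and is racemic at a carbon that is erased when quinone methide 16 forms. The forward reaction must generate 16 and the acyl anion in the same molecule under a base too weak to enolise 17, and a chiral carbene must choose the face of C3.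

**Sulfone aldehyde 15 from diol 13 and sulfinate 14.** The C3–S bond is cut and the aldehyde is returned to its cyclic acetal. A 2-(1-hydroxyalkyl)phenol ionises under mild acid and is captured by sulfinate, which is the standard way to such sulfones. The same aqueous acid frees the aldehyde, so no separate unmasking step is needed.

**Diol 13 from ketone 12, and 12 from bromide 10 and stannane 11.** The C3–H bond is cut (ketone reduction), then the C5'–C(prenyl) bond (Stille coupling). The prenyl group is placed after all electrophilic bromine chemistry is finished. The ring B phenol is already free at this stage, so no allyl ether meets hot palladium and stannane.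

**Phenol 10 from allyl ether 9.** The ring B phenol must be capped while the α-bromoketone exists, or it closes to the benzofuran-3(2H)-one. An allyl ether is preferred to an acetal-type group. An acetal-type group would have to leave in the same acid that frees the aldehyde and would release a formaldehyde equivalent next to a free benzylic alcohol, which invites 1,3-benzodioxine formation. The allyl group leaves under neutral palladium catalysis with the acetal and silyl ether untouched.

**Ether 9 from bromoketone 5 and phenol 8.** The O1–C2 bond is cut. Alkylation of a phenol by a phenacyl bromide is fast and reliable and joins the two halves in one step. It requires the ring A aldehyde to be masked, because a free salicylaldehyde would go on to the 2-aroylbenzofuran by aldol condensation, and the later hydride step needs the mask as well.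

**Bromoketone 5 from paeonol 1, and phenol 8 from aldehyde 6.** Paeonol already carries the C1' carbon chain, the 2'-hydroxyl and the 4'-methoxyl. Ring bromination gives 2, allylation gives 3, and α-bromination through silyl enol ether 4 gives 5. Aldehyde 6 is silylated at the non-chelated 4-hydroxyl to 7 and acetalised to 8.

## Roads not taken

**Alternative 1:** The cut is through C2–C3 and C3–C4, with C3 arriving as a carbene carbon. Forward, the arylchlorocarbene from ring B chlorodiazirine A3 would cyclopropanate ring A silyloxybenzofuran A2, and the adduct would open with loss of chloride and silyl to give isoflavone A1. The merits are real: two skeletal bonds in one step, full convergence, and ring B delivered intact. The weak point for this target is that A1 is flat. C3 would have to be set afterwards by asymmetric conjugate reduction of the C2=C3 bond in the presence of the prenyl alkene, which itself must be coupled on after the carbene step because the carbene would attack it. Two methoxymethyl ethers then need acid, next to a labile stereocentre in a compound that dehydrates to the pterocarpene. This road is better in convergence and in bonds formed per step. The chosen plan sets against it that its one new bond carries the stereocentre and that only a buffered desilylation follows.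

**Alternative 2:** The cut is through C2–C3 and C4–C4a, a formal [4+2] union. Forward, a confined chiral Brønsted acid would ionise aryloxymethyl acetate A5, the oxocarbenium ion would add to C3 of ring B enol silane A6, and ring A would close onto the silyloxocarbenium ion to give isoflavan A4. This is the most convergent of the four plans and makes two C–C bonds, ring C and the stereocentre together. Its weak points are that C4 arrives as a silyl-protected alcohol, so the silyl group must be removed and a benzylic alcohol oxidised to the ketone beside the new stereocentre without epimerisation. Three silyl ethers must come off in all. The prenyl alkene is a competing π-nucleophile and a site of protonation under a strong acid. The enantioselective version with an aryloxymethyl cation has no close precedent, so two uncertain events are stacked in one step. The chosen plan forms fewer bonds in its key step but delivers C4 directly as the ketone, and both halves of its mechanism are individually established.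

**Alternative 3:** The cut is O1–C2. Forward, the ring A phenol of α-aryl enone A8 would add 6-endo-trig under a chiral phosphoric acid, and the enol would be protonated enantioselectively at C3 to give isoflavanone A7. This road is shorter than the chosen one, rests on classical deoxybenzoin and methylenation chemistry, and its ring closure is certain. Its weakness is that the stereocentre is made by proton transfer to an enol, the same process by which it is lost. Uncatalysed phenol addition to the α-methylene ketone is a racemic background path, and the product can re-enolise under the same acid. The two methoxymethyl ethers then need acid, which risks racemisation, pterocarpene formation and prenyl hydration. Against the shorter route the chosen plan sets configuration fixed in a C–C bond with no uncatalysed path to the ketone, and a last step that is close to neutral.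

Key step: step 11

The enantiomer of the aminoindanol triazolium is chosen so that it delivers the 3S product. The first run shows the sense of induction, and either form of the salt can be made from the corresponding commercial enantiomer of cis-1-amino-2-indanol.

## Route

Step 1
Reactants: 1 paeonol, 1-(2-hydroxy-4-methoxyphenyl)ethanone
Product: 2 1-(5-bromo-2-hydroxy-4-methoxyphenyl)ethanone
Conditions: NBS, MeCN, 0 °C to rt
Reagents that add atoms: N-bromosuccinimide, O=C1CCC(=O)N1Br
Why: Electrophilic aromatic bromination; hydroxyl and methoxyl both direct to C5 (para to OH, ortho to OMe), and the position between the two oxygens is hindered.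

Step 2
Reactants: 2 1-(5-bromo-2-hydroxy-4-methoxyphenyl)ethanone
Product: 3 1-[2-(allyloxy)-5-bromo-4-methoxyphenyl]ethanone
Conditions: allyl bromide, K2CO3, DMF, 60 °C
Reagents that add atoms: allyl bromide, C=CCBr
Why: Williamson etherification of the chelated phenol; the cap prevents 5-exo-tet closure to the benzofuran-3(2H)-one once the α-bromide is present and is removable later under neutral conditions.

Step 3
Reactants: 3 1-[2-(allyloxy)-5-bromo-4-methoxyphenyl]ethanone
Product: 5 2-bromo-1-[2-(allyloxy)-5-bromo-4-methoxyphenyl]ethanone, via trimethylsilyl enol ether 4 (not isolated)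
Conditions: TMSOTf, Et3N, CH2Cl2, 0 °C; then NBS, THF, −78 to 0 °C
Reagents that add atoms: N-bromosuccinimide, O=C1CCC(=O)N1Br; trimethylsilyl triflate, C[Si](C)(C)OS(=O)(=O)C(F)(F)F (its silyl group stays only in intermediate 4)
Why: α-Bromination of a methyl ketone through its silyl enol ether; the enol ether is far more nucleophilic than the allyl alkene or the arene, so one bromine is delivered to the α-carbon without free HBr.

Step 4
Reactants: 6 2,4-dihydroxybenzaldehyde
Product: 7 2-hydroxy-4-(triisopropylsilyloxy)benzaldehyde
Conditions: TIPSCl, imidazole, CH2Cl2, 0 °C to rt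
Reagents that add atoms: chlorotriisopropylsilane, CC(C)[Si](Cl)(C(C)C)C(C)C
Why: Selective silylation of the 4-hydroxyl; the 2-hydroxyl is hydrogen-bonded to the formyl group and is much less reactive.

Step 5
Reactants: 7 2-hydroxy-4-(triisopropylsilyloxy)benzaldehyde
Product: 8 2-(5,5-dimethyl-1,3-dioxan-2-yl)-5-(triisopropylsilyloxy)phenol
Conditions: 2,2-dimethylpropane-1,3-diol, PPTS (cat.), benzene, reflux, Dean–Stark; Et3N quench
Reagents that add atoms: 2,2-dimethylpropane-1,3-diol, OCC(C)(C)CO
Why: Acid-catalysed acetalisation driven by azeotropic removal of water; the cyclic acetal shields the aldehyde from aldol condensation in step 6 and from hydride in step 9.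

Step 6
Reactants: 5 2-bromo-1-[2-(allyloxy)-5-bromo-4-methoxyphenyl]ethanone; 8 2-(5,5-dimethyl-1,3-dioxan-2-yl)-5-(triisopropylsilyloxy)phenol
Product: 9 1-[2-(allyloxy)-5-bromo-4-methoxyphenyl]-2-[2-(5,5-dimethyl-1,3-dioxan-2-yl)-5-(triisopropylsilyloxy)phenoxy]ethanone
Conditions: K2CO3, acetone, rt
Reagents that add atoms: none
Why: Williamson ether synthesis with a phenacyl bromide, whose SN2 reactivity is raised by the adjacent carbonyl; with the aldehyde masked no benzofuran-forming aldol can follow.

Step 7
Reactants: 9 1-[2-(allyloxy)-5-bromo-4-methoxyphenyl]-2-[2-(5,5-dimethyl-1,3-dioxan-2-yl)-5-(triisopropylsilyloxy)phenoxy]ethanone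
Product: 10 1-(5-bromo-2-hydroxy-4-methoxyphenyl)-2-[2-(5,5-dimethyl-1,3-dioxan-2-yl)-5-(triisopropylsilyloxy)phenoxy]ethanone
Conditions: Pd(PPh3)4 (cat.), morpholine, THF, rt
Reagents that add atoms: none
Why: Palladium-catalysed deallylation (Tsuji–Trost allyl transfer to an amine); zerovalent palladium ionises the allyl aryl ether at room temperature, where the electron-rich aryl bromide does not undergo oxidative addition, and acetal and silyl ether are inert.

Step 8
Reactants: 10 1-(5-bromo-2-hydroxy-4-methoxyphenyl)-2-[2-(5,5-dimethyl-1,3-dioxan-2-yl)-5-(triisopropylsilyloxy)phenoxy]ethanone; 11 tributyl(3-methylbut-2-enyl)stannane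
Product: 12 2-[2-(5,5-dimethyl-1,3-dioxan-2-yl)-5-(triisopropylsilyloxy)phenoxy]-1-[2-hydroxy-4-methoxy-5-(3-methylbut-2-enyl)phenyl]ethanone
Conditions: Pd(PPh3)4, DMF, 95 °C
Reagents that add atoms: none
Why: Stille coupling of an aryl bromide with a prenylstannane, expected to join at the primary allyl terminus; fluoride-free conditions keep the silyl ether, and the chelated phenol is tolerated.

Step 9
Reactants: 12 2-[2-(5,5-dimethyl-1,3-dioxan-2-yl)-5-(triisopropylsilyloxy)phenoxy]-1-[2-hydroxy-4-methoxy-5-(3-methylbut-2-enyl)phenyl]ethanone
Product: 13 racemic 2-{2-[2-(5,5-dimethyl-1,3-dioxan-2-yl)-5-(triisopropylsilyloxy)phenoxy]-1-hydroxyethyl}-5-methoxy-4-(3-methylbut-2-enyl)phenol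
Conditions: NaBH4, THF/MeOH, 0 °C
Reagents that add atoms: none
Why: Borohydride reduction of the aryl ketone; the carbinol centre is formed racemic, which does not matter because this carbon becomes planar in step 11.

Step 10
Reactants: 13 racemic 2-{2-[2-(5,5-dimethyl-1,3-dioxan-2-yl)-5-(triisopropylsilyloxy)phenoxy]-1-hydroxyethyl}-5-methoxy-4-(3-methylbut-2-enyl)phenol; 14 sodium p-toluenesulfinate
Product: 15 racemic 2-{2-[2-hydroxy-4-methoxy-5-(3-methylbut-2-enyl)phenyl]-2-(p-tolylsulfonyl)ethoxy}-4-(triisopropylsilyloxy)benzaldehyde
Conditions: 14 (3 equiv), 1 M aq HCl, THF, rt; work-up without basic wash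
Reagents that add atoms: water, O
Why: Acid-mediated SN1 substitution of a 2-hydroxybenzylic alcohol by sulfinate at sulfur, the usual preparation of 2-(1-sulfonylalkyl)phenols, here favoured by the ortho-hydroxyl and para-methoxyl; the same aqueous acid hydrolyses the cyclic acetal to the aldehyde.

Step 11
Reactants: 15 racemic 2-{2-[2-hydroxy-4-methoxy-5-(3-methylbut-2-enyl)phenyl]-2-(p-tolylsulfonyl)ethoxy}-4-(triisopropylsilyloxy)benzaldehyde
Product: 17 (3S)-3-[2-hydroxy-4-methoxy-5-(3-methylbut-2-enyl)phenyl]-7-(triisopropylsilyloxy)chroman-4-one, via ortho-quinone methide aldehyde 16 (not isolated)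
Conditions: cis-2-(pentafluorophenyl)-5a,10b-dihydro-4H,6H-indeno[2,1-b][1,2,4]triazolo[4,3-d][1,4]oxazin-2-ium tetrafluoroborate (15 mol%, enantiomer giving the 3S configuration of 17), K2HPO4 (2.5 equiv), 4 Å MS, toluene (0.01 M), 0 °C to rt
Reagents that add atoms: none
Why: Proposed new method: an intramolecular Stetter-type acyl-anion addition in which the acceptor is an ortho-quinone methide instead of an enoate; the closest known reactions are the asymmetric intramolecular Stetter closure of 2-(alkenyloxy)benzaldehydes to 3-substituted chroman-4-ones and the intermolecular carbene-catalysed addition of aldehydes to ortho-quinone methides released from 2-(1-sulfonylalkyl)phenols. The phosphate deprotonates the ring B phenol, whose phenoxide expels p-toluenesulfinate to give quinone methide 16, while the carbene adds to the ring A aldehyde and proton transfer gives the Breslow enaminol. Its nucleophilic carbon, the future C4, attacks the methide carbon C3, which rearomatises ring B, and collapse of the adduct releases the carbene and the C4 ketone. Ring C closes in the 6-exo-trig mode, because the C3=C1' bond that is attacked lies outside the new six-membered ring. The C3 stereocentre is set by the chiral carbene, whose fused indane blocks one face of the enaminol so that the tethered methide is approached on one enantiotopic face; the racemic sulfone carbon is erased beforehand and has no influence. No uncatalysed path leads to the ketone, so there is no racemic background closure. The step needs ring closure to outrun tautomerisation of 16 to the 2-hydroxystyryl enol ether, capture of the carbene by 16 and intermolecular benzoin coupling; the short tether, high dilution and slow base-limited release of 16 are relied on for this. The weak heterogeneous base is chosen so that the α-aryl ketone, once formed, is not enolised.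

Step 12
Reactants: 17 (3S)-3-[2-hydroxy-4-methoxy-5-(3-methylbut-2-enyl)phenyl]-7-(triisopropylsilyloxy)chroman-4-one
Product: 18 (3S)-7-hydroxy-3-[2-hydroxy-4-methoxy-5-(3-methylbut-2-enyl)phenyl]chroman-4-one
Conditions: TBAF, AcOH (1.5 equiv per fluoride), THF, 0 °C
Reagents that add atoms: none
Why: Fluoride desilylation of an aryl silyl ether that is activated by the para carbonyl; acetic acid keeps the medium too weakly basic to epimerise C3 and too weakly acidic to dehydrate the 2'-hydroxyisoflavanone or touch the prenyl group.

## Compound list

1 | paeonol, 1-(2-hydroxy-4-methoxyphenyl)ethanone | CC(=O)c1ccc(OC)cc1O | starting material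
2 | 1-(5-bromo-2-hydroxy-4-methoxyphenyl)ethanone | CC(=O)c1cc(Br)c(OC)cc1O | intermediate
3 | 1-[2-(allyloxy)-5-bromo-4-methoxyphenyl]ethanone | CC(=O)c1cc(Br)c(OC)cc1OCC=C | intermediate
4 | {1-[2-(allyloxy)-5-bromo-4-methoxyphenyl]ethenyloxy}trimethylsilane | C=C(O[Si](C)(C)C)c1cc(Br)c(OC)cc1OCC=C | intermediate
5 | 2-bromo-1-[2-(allyloxy)-5-bromo-4-methoxyphenyl]ethanone | BrCC(=O)c1cc(Br)c(OC)cc1OCC=C | intermediate
6 | 2,4-dihydroxybenzaldehyde | O=Cc1ccc(O)cc1O | starting material
7 | 2-hydroxy-4-(triisopropylsilyloxy)benzaldehyde | O=Cc1ccc(O[Si](C(C)C)(C(C)C)C(C)C)cc1O | intermediate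
8 | 2-(5,5-dimethyl-1,3-dioxan-2-yl)-5-(triisopropylsilyloxy)phenol | CC1(C)COC(OC1)c1ccc(O[Si](C(C)C)(C(C)C)C(C)C)cc1O | intermediate
9 | 1-[2-(allyloxy)-5-bromo-4-methoxyphenyl]-2-[2-(5,5-dimethyl-1,3-dioxan-2-yl)-5-(triisopropylsilyloxy)phenoxy]ethanone | C=CCOc1cc(OC)c(Br)cc1C(=O)COc1cc(O[Si](C(C)C)(C(C)C)C(C)C)ccc1C1OCC(C)(C)CO1 | intermediate
10 | 1-(5-bromo-2-hydroxy-4-methoxyphenyl)-2-[2-(5,5-dimethyl-1,3-dioxan-2-yl)-5-(triisopropylsilyloxy)phenoxy]ethanone | COc1cc(O)c(cc1Br)C(=O)COc1cc(O[Si](C(C)C)(C(C)C)C(C)C)ccc1C1OCC(C)(C)CO1 | intermediate
11 | tributyl(3-methylbut-2-enyl)stannane | CCCC[Sn](CCCC)(CCCC)CC=C(C)C | starting material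
12 | 2-[2-(5,5-dimethyl-1,3-dioxan-2-yl)-5-(triisopropylsilyloxy)phenoxy]-1-[2-hydroxy-4-methoxy-5-(3-methylbut-2-enyl)phenyl]ethanone | COc1cc(O)c(cc1CC=C(C)C)C(=O)COc1cc(O[Si](C(C)C)(C(C)C)C(C)C)ccc1C1OCC(C)(C)CO1 | intermediate
13 | racemic 2-{2-[2-(5,5-dimethyl-1,3-dioxan-2-yl)-5-(triisopropylsilyloxy)phenoxy]-1-hydroxyethyl}-5-methoxy-4-(3-methylbut-2-enyl)phenol | COc1cc(O)c(cc1CC=C(C)C)C(O)COc1cc(O[Si](C(C)C)(C(C)C)C(C)C)ccc1C1OCC(C)(C)CO1 | intermediate
14 | sodium p-toluenesulfinate | Cc1ccc(S(=O)[O-])cc1.[Na+] | starting material
15 | racemic 2-{2-[2-hydroxy-4-methoxy-5-(3-methylbut-2-enyl)phenyl]-2-(p-tolylsulfonyl)ethoxy}-4-(triisopropylsilyloxy)benzaldehyde | CC(C)[Si](C(C)C)(C(C)C)Oc1ccc(C=O)c(OCC(c2cc(CC=C(C)C)c(OC)cc2O)S(=O)(=O)c2ccc(C)cc2)c1 | intermediate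
16 | 2-{2-[4-methoxy-3-(3-methylbut-2-enyl)-6-oxocyclohexa-2,4-dien-1-ylidene]ethoxy}-4-(triisopropylsilyloxy)benzaldehyde (ortho-quinone methide, alkene geometry not fixed) | O=C1C=C(OC)C(CC=C(C)C)=CC1=CCOc1cc(O[Si](C(C)C)(C(C)C)C(C)C)ccc1C=O | intermediate
17 | (3S)-3-[2-hydroxy-4-methoxy-5-(3-methylbut-2-enyl)phenyl]-7-(triisopropylsilyloxy)chroman-4-one | COc1cc(O)c([C@H]2COc3cc(O[Si](C(C)C)(C(C)C)C(C)C)ccc3C2=O)cc1CC=C(C)C | intermediate
18 | (3S)-7-hydroxy-3-[2-hydroxy-4-methoxy-5-(3-methylbut-2-enyl)phenyl]chroman-4-one | COc1cc(O)c([C@H]2COc3cc(O)ccc3C2=O)cc1CC=C(C)C | target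

## Step count and risks

Total: 12 steps. Longest linear sequence: 10 steps (1, 2, 3, 6, 7, 8, 9, 10, 11, 12 from paeonol); the ring A branch adds steps 4 and 5.

**Step 11 (key step).** The quinone methide may tautomerise to the hydroxystyryl enol ether before the acyl anion reaches it. The carbene may be held as its adduct with the methide. The electron-rich aldehyde may form the enaminol slowly. Facial selection may be eroded if both alkene geometries of the methide react, and the product may epimerise if the base is too strong.

The fallback uses known chemistry, sets out from 12 and returns at 17. The acetal of 12 is hydrolysed with PPTS in wet acetone to the keto aldehyde F1. A triazolium carbene with a tertiary amine base then effects the established intramolecular crossed aldehyde–ketone benzoin closure, which forms the same C3–C4 bond and ring C and gives the 3-hydroxyisoflavanone F2. SmI2 in THF/MeOH at −78 °C cleaves the tertiary benzylic C–O bond of this α-hydroxy ketone and gives the racemic isoflavanone F3. The enantiomers are separated on a chiral stationary phase; the 3R antipode is racemised with a trace of amine base and recycled, and the 3S antipode is 17.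

**Step 10.** The benzylic cation may be diverted before sulfinate captures it, by proton loss to the enol ether followed by hydrolytic cleavage of the aryl ether, or by Friedel–Crafts attack on ring A. Acetal hydrolysis may lag, and the freed aldehyde may be held as its sulfinic acid adduct.

The fallback sets out from 13 and returns at 15, and separates C–S bond formation from aldehyde release. Preformed p-toluenesulfinic acid in dry CH2Cl2 over MgSO4 converts 13 to the sulfone acetal F4 without water present. The aldehyde is then liberated with PPTS in acetone/water at 40 °C to give 15.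

**Step 8.** Coupling may occur at the tertiary allyl terminus and give the 1,1-dimethylallyl isomer. Oxidative addition into the electron-rich bromide may be slow, with protodestannylation taking over.

The fallback sets out from 10 and returns at 12. Stille coupling with allyltributylstannane, which has no regiochemical ambiguity, gives the allyl arene F5. Cross-metathesis with excess 2-methyl-2-butene and the second-generation Grubbs catalyst in CH2Cl2 at 40 °C then converts the allyl group to prenyl and gives 12.

**Step 6.** The acetal of phenol 8 may be lost on handling or in the flask, after which the keto aldehyde condenses to the 2-aroylbenzofuran. Carbonate may also cleave the silyl ether.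

The fallback sets out from 5 and returns at 9, and avoids base in the ether-forming step. Sodium formate in aqueous ethanol at reflux converts 5 to the hydroxy ketone F6. Mitsunobu etherification of F6 with phenol 8 (PPh3, DIAD, THF, 0 °C) then gives 9 under neutral conditions.

## Further compounds

F1 | step 11 | 2-{2-[2-hydroxy-4-methoxy-5-(3-methylbut-2-enyl)phenyl]-2-oxoethoxy}-4-(triisopropylsilyloxy)benzaldehyde | COc1cc(O)c(cc1CC=C(C)C)C(=O)COc1cc(O[Si](C(C)C)(C(C)C)C(C)C)ccc1C=O
F2 | step 11 | racemic 3-hydroxy-3-[2-hydroxy-4-methoxy-5-(3-methylbut-2-enyl)phenyl]-7-(triisopropylsilyloxy)chroman-4-one | COc1cc(O)c(cc1CC=C(C)C)C1(O)COc2cc(O[Si](C(C)C)(C(C)C)C(C)C)ccc2C1=O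
F3 | step 11 | racemic 3-[2-hydroxy-4-methoxy-5-(3-methylbut-2-enyl)phenyl]-7-(triisopropylsilyloxy)chroman-4-one | COc1cc(O)c(cc1CC=C(C)C)C1COc2cc(O[Si](C(C)C)(C(C)C)C(C)C)ccc2C1=O
F4 | step 10 | racemic 2-{2-[2-(5,5-dimethyl-1,3-dioxan-2-yl)-5-(triisopropylsilyloxy)phenoxy]-1-(p-tolylsulfonyl)ethyl}-5-methoxy-4-(3-methylbut-2-enyl)phenol | CC1(C)COC(OC1)c1ccc(O[Si](C(C)C)(C(C)C)C(C)C)cc1OCC(c1cc(CC=C(C)C)c(OC)cc1O)S(=O)(=O)c1ccc(C)cc1
F5 | step 8 | 1-(5-allyl-2-hydroxy-4-methoxyphenyl)-2-[2-(5,5-dimethyl-1,3-dioxan-2-yl)-5-(triisopropylsilyloxy)phenoxy]ethanone | COc1cc(O)c(cc1CC=C)C(=O)COc1cc(O[Si](C(C)C)(C(C)C)C(C)C)ccc1C1OCC(C)(C)CO1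
F6 | step 6 | 1-[2-(allyloxy)-5-bromo-4-methoxyphenyl]-2-hydroxyethanone | OCC(=O)c1cc(Br)c(OC)cc1OCC=C
A1 | alternative 1 | 5'-bromo-4'-methoxy-7,2'-bis(methoxymethoxy)isoflavone | COCOc1ccc2c(c1)occ(-c1cc(Br)c(OC)cc1OCOC)c2=O
A2 | alternative 1 | 3-(tert-butyldimethylsilyloxy)-6-(methoxymethoxy)benzofuran | COCOc1ccc2c(c1)occ2O[Si](C)(C)C(C)(C)C
A3 | alternative 1 | 3-[5-bromo-4-methoxy-2-(methoxymethoxy)phenyl]-3-chloro-3H-diazirine | COCOc1cc(OC)c(Br)cc1C1(Cl)N=N1
A4 | alternative 2 | (3S)-4'-methoxy-5'-prenyl-7,2'-bis(triisopropylsilyloxy)-4-(trimethylsilyloxy)isoflavan, 3,4-trans | COc1cc(O[Si](C(C)C)(C(C)C)C(C)C)c([C@H]2COc3cc(O[Si](C(C)C)(C(C)C)C(C)C)ccc3[C@@H]2O[Si](C)(C)C)cc1CC=C(C)C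
A5 | alternative 2 | [3-(triisopropylsilyloxy)phenoxy]methyl acetate | CC(=O)OCOc1cccc(O[Si](C(C)C)(C(C)C)C(C)C)c1
A6 | alternative 2 | trimethyl{(E)-2-[4-methoxy-5-(3-methylbut-2-enyl)-2-(triisopropylsilyloxy)phenyl]ethenyloxy}silane | COc1cc(O[Si](C(C)C)(C(C)C)C(C)C)c(/C=C/O[Si](C)(C)C)cc1CC=C(C)C
A7 | alternative 3 | (3S)-4'-methoxy-7,2'-bis(methoxymethoxy)-5'-prenylisoflavanone | COc1cc(OCOC)c([C@H]2COc3cc(OCOC)ccc3C2=O)cc1CC=C(C)C
A8 | alternative 3 | 1-[2-hydroxy-4-(methoxymethoxy)phenyl]-2-[4-methoxy-2-(methoxymethoxy)-5-(3-methylbut-2-enyl)phenyl]prop-2-en-1-one | C=C(C(=O)c1ccc(OCOC)cc1O)c1cc(CC=C(C)C)c(OC)cc1OCOC
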